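L is the reagent we question first, and the three earlier runs are what we have to question it with.

all flasks: Q 1.05 equiv
- spring: X 0.50 M; E 1.1 equiv; L 0.50 equiv; run made earlier
- midnight: X 0.25 M; E 1.1 equiv; L 0.50 equiv; run made earlier
- summer: X 0.38 M; E 1.1 equiv; L 0.50 equiv; run made earlier
- blue: X 0.50 M (fed, over 5.0 h); E 1.10 equiv; L 0.500 equiv; all else is in the flask from the start; the feed brings no volume worth counting; time 8.0 h
- green: X 0.50 M; E 1.10 equiv; L 0.500 equiv; everything together at the start; time 8.0 h
- violet: X 0.50 M; E 1.10 equiv; L 0.500 equiv (fed, over 5.0 h); all else is in the flask from the start; the feed brings no volume worth counting; time 8.0 h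

| run | time / h | Z / % |
|---|---|---|
| spring | 1.00 | 8.5 |
| spring | 2.50 | 11.4 |
| spring | 3.00 | 13.7 |
| spring | 5.00 | 10.9 |
| spring | 6.00 | 10.3 |
| spring | 8.00 | 14.4 |
| midnight | 0.500 | 1.0 |
| midnight | 1.33 | 2.1 |
| midnight | 2.50 | 6.4 |
| midnight | 4.00 | 6.0 |
| midnight | 6.00 | 7.8 |
| midnight | 8.00 | 9.3 |
| midnight | 10.0 | 8.2 |
| summer | 1.33 | 7.9 |
| summer | 3.00 | 8.4 |
| summer | 4.00 | 10.4 |
| summer | 6.00 | 10.1 |
| summer | 8.00 | 8.0 |
| summer | 10.0 | 13.0 |

(readings scatter by 1 percentage point)

- what was read earlier has a scatter of 1 percentage point, one standard deviation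

- the flask that comes out highest in amount of Z, in percent of the X charged, or "all alike" when all lie within 1.5 percentage points (blue / green / violet / all alike)
- Z at the end, in percent of the X charged, blue
- Z at the end, in percent of the X charged, green
- Z at the end, in percent of the X charged, violet

Did Z stop for lack of L? From 2.50 h on, the spring readings scatter about a flat 12.1 % of the X charged. That is a quarter of the L charged, so Z does not use up L.

Is the stop a balance, then? The spring plateau gives 0.321 for the lock ratio, which is Z on the plateau divided by the L not held in Z, both as fractions of the X charged. The midnight run levels near 7.54 %, a lock ratio of 0.178. As a reading, the ratio falls by a factor of 1.81 while the charge falls by 2.00. With the equivalents held, the plateau share of X read in these two runs is not fixed, 12.1 % against 7.54 %, so we read the plateau as a balance between L and a partner made from X (thermodynamic control).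

Can a fed flask reach that balance in time? The spring reading at 1.00 h is 70.0 % of its plateau as read, which, taken as a first-order rise, reads as a rise time of 0.830 h. A feed of 5.0 h leaves 3.00 h, which is 3.61 rise times. Our reckoning assumes that feeding leaves the share of X reaching the partner unchanged, and on that assumption blue, green and violet all end near 12.1 %, within the margin.

The forecast named violet, with blue 6.5 %, green 12.7 % and violet 17 %, holding that “Feeding X starves the higher-order path”.

The flasks come out all alike, with blue at 13.7 %, green at 12.8 % and violet at 12.8 %.

    X + E → J (k = 0.131 M⁻¹ min⁻¹)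
    Q + J → D (k = 0.197 M⁻¹ min⁻¹)
    L + D ⇌ Z (K = 3.50 M⁻¹, k = 0.0700 M⁻¹ min⁻¹)
    X + Q → G (k = 0.416 M⁻¹ min⁻¹)

In green, with the other concentrations as charged, the forward passing of L + D into Z alone has a half-life of 0.66 h, shorter than the 8.0 h of the run. Violet ends with a lock ratio of 0.345, which divided by its D of 19.8 % gives 1.74. The flask like violet but with 0.120 equiv of L ends at 3.99 % of Z and 28.6 % of D, a lock ratio of 0.499, which divided by that D gives 1.74.

The earlier runs and the new flask stem from a simulated flask for an exercise, and the scatter is random.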